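**Retrosynthetic overview**
- Structural feature used: in cyclopentane ring B (a = spiro carbon between the two ring A carbonyls, b = CH‑isopropyl, c and d = CH2, e = pinane C‑2), the CH2 d is bonded to e on the face anti to the gem‑dimethyl bridge (C‑6), and a sits on the shielded syn face. d can therefore be brought in as a one‑carbon unit that attacks an a=e double bond from the open face.
- Ring B is disconnected at a–b (radical 5‑exo closure onto a prenyl alkene, then hydrogenation of the isopropenyl group) and at c–d (homoconjugate opening of a spiro cyclopropane by a prenyl cuprate).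
- The cyclopropane a–d–e is a temporary ring: bonds d–e and a–d come from dimethylsulfoxonium methylide and the nopinylidene ring A dione, and a–d is broken again in the next step.
- The alkylidene comes from (−)‑nopinone (ozonolysis of (+)‑β‑pinene) and the ring A dione, which is made from 2,4,6‑trihydroxybenzoic acid by ester‑blocked O‑/C‑methylation with dearomatisation.
- Order of ring formation: ring A (dearomatisation), temporary cyclopropane on the pinane, ring B.

Key step: step 7

Remark (assumptions): (1R,5R)‑(+)‑β‑pinene is taken as purchasable in high enantiomeric purity. Compounds with an enolisable CH between the two ring A carbonyls are drawn as one tautomer, and the configuration at that carbon is left open because enolisation erases it.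

**Step 1**
Reactants: 1 (+)‑β‑pinene
Product: 3 (−)‑nopinone, via ozonide 2 (not isolated)
Conditions: O3, CH2Cl2, −78 °C; then PPh3, −78 °C → rt
Reagents that add atoms: ozone, O=[O+][O-]
Why: Ozonolysis (Criegee mechanism) cleaves only the exocyclic C2=CH2 bond, PPh3 reduces the ozonide, and both bridgehead stereocentres of the pinane are carried over unchanged.

**Step 2**
Reactants: 4 2,4,6‑trihydroxybenzoic acid
Product: 5 benzyl 2,4,6‑trihydroxybenzoate
Conditions: BnBr, KHCO3, DMF, rt
Reagents that add atoms: benzyl bromide, BrCc1ccccc1
Why: Hydrogen carbonate ionises only the carboxylic acid, so SN2 O‑alkylation of the carboxylate gives the benzyl ester with the phenols free; the ester will block the ring carbon between the two later carbonyls and is removable by hydrogenolysis.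

**Step 3**
Reactants: 5 benzyl 2,4,6‑trihydroxybenzoate
Product: 6 benzyl 2,6‑dihydroxy‑4‑methoxybenzoate
Conditions: MeI (1.05 equiv), K2CO3 (1.0 equiv), acetone, rt
Reagents that add atoms: iodomethane, CI
Why: Williamson etherification is selective for the 4‑OH, which is the most acidic phenol and the only one not hydrogen‑bonded to the ester carbonyl.

**Step 4**
Reactants: 6 benzyl 2,6‑dihydroxy‑4‑methoxybenzoate
Product: 9 benzyl 2‑hydroxy‑4‑methoxy‑3,3,5‑trimethyl‑6‑oxocyclohexa‑1,4‑diene‑1‑carboxylate, via monomethyl benzoate 7 (not isolated), via dimethyl benzoate 8 (not isolated)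
Conditions: MeI (excess), NaOMe, MeOH, 0 °C → rt; then cold dilute HCl
Reagents that add atoms: iodomethane, CI
Why: Nuclear C‑methylation of the resorcinolate in methanol (alkylative dearomatisation) methylates both free ring positions and then one already methylated carbon; because 8 is symmetric the methoxy group must end between C‑Me and CMe2, the acyl‑bearing carbon is not alkylated, and the ester flanked by two phenoxides should resist methoxide.

**Step 5**
Reactants: 9 benzyl 2‑hydroxy‑4‑methoxy‑3,3,5‑trimethyl‑6‑oxocyclohexa‑1,4‑diene‑1‑carboxylate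
Product: 11 ring A dione (5‑methoxy‑4,6,6‑trimethylcyclohex‑4‑ene‑1,3‑dione), via diketo acid 10 (not isolated)
Conditions: H2 (1 atm), Pd/C, EtOAc, rt
Reagents that add atoms: none
Why: Hydrogenolysis of the benzyl ester gives a β,β'‑diketo acid that should lose CO2 spontaneously under neutral conditions, and the tetrasubstituted vinylogous ester double bond is not expected to be reduced.

**Step 6**
Reactants: 3 (−)‑nopinone; 11 ring A dione
Product: 13 nopinylidene ring A dione, via aldol TiCl3 alkoxide 12 (not isolated)
Conditions: TiCl4, pyridine, THF, 0 °C → rt; used promptly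
Reagents that add atoms: none
Why: TiCl4/pyridine Knoevenagel condensation: the TiCl3 enolate of the cyclic dione adds to the TiCl4‑activated ketone and the aldolate eliminates irreversibly, which drives condensation with a hindered ketone; no stereocentre is touched and the alkene geometry is left open because it is erased later.

**Step 7**
Reactants: 13 nopinylidene ring A dione; 14 trimethylsulfoxonium iodide
Product: 16 dispiro cyclopropane joining ring A and the pinane, via sulfoxonium enolate betaine 15 (not isolated)
Conditions: 14 (1.05 equiv), NaH (1.0 equiv), THF/DMSO (5:1), rt; then 13, −20 → 0 °C, short reaction time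
Reagents that add atoms: none
Why: Corey–Chaykovsky cyclopropanation (Michael‑initiated ring closure): the methylide carbon adds to the β‑carbon e of the cross‑conjugated, doubly activated alkylidene 13 to give the betaine 15, whose enolate carbon a then displaces dimethyl sulfoxide from the new CH2 (d). The closest known reactions are the cyclopropanations of alkylidene malonates and 2‑alkylidene 1,3‑diones with dimethylsulfoxonium methylide, including substrates that carry γ‑hydrogens. The only ring closed is the cyclopropane a–d–e, by a 3‑exo‑tet C‑alkylation, the closure by which 2‑(2‑sulfonioethyl)‑1,3‑dione enolates are known to give spirocyclopropanes in preference to O‑alkylated dihydrofurans. The stereocentre e is set by the pinane: the ylide should approach the exocyclic alkene on the face anti to the gem‑dimethyl bridge (the face used in hydroboration and epoxidation of β‑pinene), so d ends anti and a syn to the bridge. The spiro carbon a forms without control (alkene geometry, bond rotation in 15), which does not matter because a becomes planar again when the ring is opened. The step needs conjugate addition to win over γ‑deprotonation at pinane C‑3 and over attack at the ketones; this rests on the high electrophilicity of the alkylidene dione, on the stabilised ylide that prefers 1,4‑addition, and on using no excess ylide at low temperature.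

**Step 8**
Reactants: 16 dispiro cyclopropane; 17 prenylmagnesium chloride
Product: 18 ring‑opened dione carrying a 4‑methylpent‑3‑enyl chain on pinane C‑2
Conditions: 17 (2.4 equiv), CuBr·SMe2 (1.2 equiv), THF, −78 °C; then 16, −78 → −40 °C; aq. NH4Cl
Reagents that add atoms: none
Why: Homoconjugate (SN2‑type) addition of a soft allylic cuprate to a spiro‑activated cyclopropane should occur at the CH2 d, the only unhindered electrophilic carbon, with the dione enolate as leaving group and the prenyl unit transferred through its CH2 terminus; e is not touched and the stereocentre a of the cyclopropane is erased.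

**Step 9**
Reactants: 18 ring‑opened dione
Product: 21 isopropenyl dispiro dione, via dione radical 19 (not isolated), via cyclised tertiary radical 20 (not isolated)
Conditions: Mn(OAc)3·2H2O (2.2 equiv), Cu(OAc)2·H2O (0.5 equiv), degassed AcOH, 25 °C
Reagents that add atoms: none
Why: Mn(OAc)3‑mediated oxidative radical cyclisation: trivalent manganese oxidises the enolised dione to the electrophilic radical 19, which adds 5‑exo to the CH terminus of the trisubstituted alkene, and divalent copper converts radical 20 into the isopropenyl group; a chair‑like transition state with the bulkier bridgehead side of e pseudo‑equatorial should place the new group at b trans to pinane C‑1, and the carbonyl buttressed in‑plane by the vinylic methyl should lie beside the pinane CH2 (C‑3), which together give the required configurations at a and b.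

**Step 10**
Reactants: 21 isopropenyl dispiro dione
Product: 22 target CNP0307059.1
Conditions: H2 (1–3 atm), RhCl(PPh3)3 (cat.), benzene/EtOH, rt
Reagents that add atoms: none
Why: Homogeneous hydrogenation with RhCl(PPh3)3 should reduce the 1,1‑disubstituted isopropenyl double bond and leave the tetrasubstituted vinylogous ester; no stereocentre is formed and the catalyst does not promote double‑bond migration that would endanger C‑b.

**Compound list**
1 | (+)‑β‑pinene, (1R,5R)‑6,6‑dimethyl‑2‑methylidenebicyclo[3.1.1]heptane | C=C1CC[C@@H]2C[C@H]1C2(C)C | starting material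
2 | β‑pinene ozonide (spiro 1,2,4‑trioxolane at pinane C‑2, either configuration at the spiro carbon) | O1OC2(OC1)CC[C@@H]1C[C@H]2C1(C)C | intermediate (not isolated)
3 | (−)‑nopinone, (1S,5R)‑6,6‑dimethylbicyclo[3.1.1]heptan‑2‑one | O=C1CC[C@@H]2C[C@H]1C2(C)C | intermediate
4 | 2,4,6‑trihydroxybenzoic acid | OC(=O)c1c(O)cc(O)cc1O | starting material
5 | benzyl 2,4,6‑trihydroxybenzoate | O=C(OCc1ccccc1)c1c(O)cc(O)cc1O | intermediate
6 | benzyl 2,6‑dihydroxy‑4‑methoxybenzoate | COc1cc(O)c(C(=O)OCc2ccccc2)c(O)c1 | intermediate
7 | benzyl 2,6‑dihydroxy‑4‑methoxy‑3‑methylbenzoate | COc1cc(O)c(C(=O)OCc2ccccc2)c(O)c1C | intermediate (not isolated)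
8 | benzyl 2,6‑dihydroxy‑4‑methoxy‑3,5‑dimethylbenzoate | COc1c(C)c(O)c(C(=O)OCc2ccccc2)c(O)c1C | intermediate (not isolated)
9 | benzyl 2‑hydroxy‑4‑methoxy‑3,3,5‑trimethyl‑6‑oxocyclohexa‑1,4‑diene‑1‑carboxylate (enol form of the 2,6‑dioxo ester) | COC1=C(C)C(=O)C(C(=O)OCc2ccccc2)=C(O)C1(C)C | intermediate
10 | 2‑hydroxy‑4‑methoxy‑3,3,5‑trimethyl‑6‑oxocyclohexa‑1,4‑diene‑1‑carboxylic acid | COC1=C(C)C(=O)C(C(O)=O)=C(O)C1(C)C | intermediate (not isolated)
11 | ring A dione, 5‑methoxy‑4,6,6‑trimethylcyclohex‑4‑ene‑1,3‑dione | COC1=C(C)C(=O)CC(=O)C1(C)C | intermediate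
12 | aldol adduct of 11 at C‑2 with the carbonyl carbon of 3, present as its TiCl3 alkoxide (shown as the free tertiary alcohol; new centres undefined) | COC1=C(C)C(=O)C(C(=O)C1(C)C)C1(O)CC[C@@H]2C[C@H]1C2(C)C | intermediate (not isolated)
13 | nopinylidene ring A dione, 2‑[(1S,5R)‑6,6‑dimethylbicyclo[3.1.1]heptan‑2‑ylidene]‑5‑methoxy‑4,6,6‑trimethylcyclohex‑4‑ene‑1,3‑dione (E/Z mixture) | COC1=C(C)C(=O)C(=C2CC[C@@H]3C[C@H]2C3(C)C)C(=O)C1(C)C | intermediate (key‑step precursor)
14 | trimethylsulfoxonium iodide | C[S+](C)(C)=O.[I-] | starting material
15 | betaine: ring A dione enolate bearing at C‑2 the pinan‑2‑yl group whose C‑2 carries CH2–S(O)Me2(+) anti to the gem‑dimethyl bridge | COC1=C(C)C(=O)C(=C([O-])C1(C)C)[C@@]1(C[S+](C)(C)=O)CC[C@@H]2C[C@H]1C2(C)C | intermediate (not isolated)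
16 | dispiro cyclopropane: cyclopropane C‑1 = C‑2 of the ring A dione (configuration open), C‑2 = pinane C‑2 (R; cyclopropane CH2 anti, dione carbon syn to the gem‑dimethyl bridge), C‑3 = CH2; pinane bridgeheads 1S,5R | COC1=C(C)C(=O)C2(C(=O)C1(C)C)C[C@@]23CC[C@@H]2C[C@H]3C2(C)C | intermediate (key‑step product)
17 | prenylmagnesium chloride (3‑methylbut‑2‑enylmagnesium chloride) | CC(C)=CC[Mg]Cl | starting material
18 | 2‑[(1S,2S,5R)‑6,6‑dimethyl‑2‑(4‑methylpent‑3‑enyl)bicyclo[3.1.1]heptan‑2‑yl]‑5‑methoxy‑4,6,6‑trimethylcyclohex‑4‑ene‑1,3‑dione (side chain anti to the gem‑dimethyl bridge; dione C‑2 enolisable) | COC1=C(C)C(=O)C(C(=O)C1(C)C)[C@@]1(CCC=C(C)C)CC[C@@H]2C[C@H]1C2(C)C | intermediate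
19 | radical of 18 at C‑2 of the dione | COC1=C(C)C(=O)[C](C(=O)C1(C)C)[C@@]1(CCC=C(C)C)CC[C@@H]2C[C@H]1C2(C)C | intermediate (not isolated)
20 | cyclised radical: skeleton of 22 with a 2‑propyl radical centre on C‑b | COC1=C(C)C(=O)[C@@]2(C(=O)C1(C)C)[C@@H]([C](C)C)CC[C@@]21CC[C@@H]2C[C@H]1C2(C)C | intermediate (not isolated)
21 | (1S,2R,2'R,3'R,5R)‑4''‑methoxy‑3'',5'',5'',6,6‑pentamethyl‑3'‑(prop‑1‑en‑2‑yl)dispiro[bicyclo[3.1.1]heptane‑2,1'‑cyclopentane‑2',1''‑cyclohex[3]ene]‑2'',6''‑dione | COC1=C(C)C(=O)[C@@]2(C(=O)C1(C)C)[C@@H](C(C)=C)CC[C@@]21CC[C@@H]2C[C@H]1C2(C)C | intermediate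
22 | CNP0307059.1, (1S,2R,2'R,3'R,5R)‑4''‑methoxy‑3'',5'',5'',6,6‑pentamethyl‑3'‑(propan‑2‑yl)dispiro[bicyclo[3.1.1]heptane‑2,1'‑cyclopentane‑2',1''‑cyclohex[3]ene]‑2'',6''‑dione (e = C‑2, a = C‑2', b = C‑3') | COC1=C(C)C(=O)[C@@]2(C(=O)C1(C)C)[C@@H](C(C)C)CC[C@@]21CC[C@@H]2C[C@H]1C2(C)C | target

**Step count**
Total steps: 10. Longest linear sequence: 9 steps (4 → 22, steps 2–10).

**Steps most likely to fail**

1. Step 7 (key step). What may go wrong: the basic ylide removes a γ‑proton at pinane C‑3 of 13, or 13 has already isomerised to its deconjugated dienol, so that an unreactive dienolate forms in place of the conjugate adduct. Alternatively, iodide or traces of acid reopen the strained cyclopropane and it recloses through oxygen to a dihydrofuran (Cloke–Wilson‑type ring expansion). Fallback: a base‑free cyclopropanation that sets out from 13. Diazomethane in Et2O at 0 °C should add as a 1,3‑dipole, carbon to e on the open face and nitrogen to a, to give the dispiro 1‑pyrazoline F1. Irradiation of F1 (Pyrex filter, CH2Cl2, −20 °C) should expel dinitrogen and close the 1,3‑diradical to the cyclopropane, which rejoins the route at 16.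

2. Step 6. What may go wrong: the condensation stalls at or reverts from the aldol stage because both partners are hindered and the tetrasubstituted alkylidene is strained; pyridine may isomerise 13 to the deconjugated enol; TiCl4 may open the cyclobutane. Fallback: raise the electrophile to the ketal level, setting out from 3 and 11. Trimethyl orthoformate in methanol with catalytic TsOH should convert 3 into nopinone dimethyl ketal F2. F2 and 11 with catalytic TMSOTf in CH2Cl2 at −40 °C (ketal variant of the Knoevenagel condensation) should undergo C‑alkylation of the dione enol and loss of two molecules of methanol without any base, rejoining the route at 13.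

3. Step 9. What may go wrong: insufficient control over the rotamer about the a–e bond and over the alkene face during radical addition, leading to epimers at a or b; or unselective oxidative termination (isopropylidene isomer, capture of a tertiary cation by a ring A carbonyl). Fallback: a polar 5‑exo closure that sets out from 16. The cuprate from allylmagnesium bromide and CuBr·SMe2 (THF, −78 °C) should open the cyclopropane at d to the but‑3‑enyl dione F3. Cross‑metathesis of F3 with methyl 2‑methylprop‑2‑enyl carbonate (second‑generation Grubbs catalyst, CH2Cl2, 40 °C) should give the allylic carbonate F4. Pd(PPh3)4 in THF (zerovalent palladium; a chiral diphosphine can be substituted to tune the face) should ionise F4, and the dione enolate should attack the internal allyl terminus in a Tsuji–Trost cyclisation that forms a–b and the isopropenyl group directly, rejoining the route at 21.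

**Further compounds**
F1 | step 7 | dispiro 1‑pyrazoline from 13 and diazomethane (ring a–N=N–CH2–e; CH2 on pinane C‑2 anti to the gem‑dimethyl bridge; configuration at a open) | COC1=C(C)C(=O)C2(N=NC[C@@]23CC[C@@H]2C[C@H]3C2(C)C)C(=O)C1(C)C
F2 | step 6 | nopinone dimethyl ketal, (1S,5R)‑2,2‑dimethoxy‑6,6‑dimethylbicyclo[3.1.1]heptane | COC1(OC)CC[C@@H]2C[C@H]1C2(C)C
F3 | step 9 | 2‑[(1S,2S,5R)‑2‑(but‑3‑enyl)‑6,6‑dimethylbicyclo[3.1.1]heptan‑2‑yl]‑5‑methoxy‑4,6,6‑trimethylcyclohex‑4‑ene‑1,3‑dione | COC1=C(C)C(=O)C(C(=O)C1(C)C)[C@@]1(CCC=C)CC[C@@H]2C[C@H]1C2(C)C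
F4 | step 9 | allylic carbonate: F3 with the chain terminus extended to CH=C(CH3)CH2OCO2CH3 (E/Z mixture) | COC1=C(C)C(=O)C(C(=O)C1(C)C)[C@@]1(CCC=C(C)COC(=O)OC)CC[C@@H]2C[C@H]1C2(C)C
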